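Leoligin is cut at the C4–C5 bond of its tetrahydrofuran (ring atoms O1, C2, C3, C4, C5). The feature used is that the C9 oxygen on C3 sits homoallylic to a C4=C7' styrene: a phosphinite bound reversibly to that oxygen steers rhodium to C4, so one hydroformylation adds C5 as a formyl group, turns C7' into the benzylic CH2, sets C4 against C3 and closes a γ-lactol on the C9 oxygen. The precursor is an Evans-aldol-derived (2R,3S)-2-styryl-3-silyloxy-3-arylpropan-1-ol whose C2 oxygen is capped so that only the C9 hydroxyl directs. Lactol reduction, acid-mediated closure of O1 between C5 and C2 and a Mitsunobu angeloylation complete the route.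

Key step: step 6

Remark on the chemistry (assumption): atom labels follow the lignan skeleton of the target (O1; C2 bears the aryl group; C3 bears the ester CH2, C9; C4 bears the benzylic CH2, C7'; C5). The target is (2S,3R,4R), 2,3-trans and 3,4-cis, with a Z (angelate) ester. The chain (2S,3S)-imide 11, (2R,3S)-alcohol 13, (3R,4R)-lactol 15 is consistent with it. The cation closure of step 8 sets C2 afresh, so the aldol is relied on for C3 only.

Step 1
Reactants: 1 (3,4-dimethoxyphenyl)acetaldehyde; 2 malonic acid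
Product: 4 (E)-4-(3,4-dimethoxyphenyl)but-3-enoic acid, via alkylidenemalonic acid 3 (not isolated)
Conditions: piperidinium acetate (cat.), DMSO, rt → 100 °C; aq. HCl work-up
Reagents that add atoms: none
Why: Knoevenagel–Doebner condensation in its β,γ-selective form, in which the alkylidenemalonic acid 3 should lose CO2 with the double bond moving into conjugation with the arene, so that the E styryl acid is the thermodynamic product.

Step 2
Reactants: 4 (E)-4-(3,4-dimethoxyphenyl)but-3-enoic acid; 5 (S)-4-benzyloxazolidin-2-one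
Product: 7 (S)-4-benzyl-3-[(E)-4-(3,4-dimethoxyphenyl)but-3-enoyl]oxazolidin-2-one, via mixed pivalic anhydride 6 (not isolated)
Conditions: PivCl, Et3N, THF, −20 °C; then 5, LiCl, −20 °C → rt
Reagents that add atoms: none
Why: N-acylation of an oxazolidinone through a mixed anhydride, in which the lithium-activated oxazolidinone should attack the unhindered acyl group of 6 while the low temperature and weak base keep the β,γ-alkene out of conjugation.

Step 3
Reactants: 7 (S)-4-benzyl-3-[(E)-4-(3,4-dimethoxyphenyl)but-3-enoyl]oxazolidin-2-one; 8 3,4-dimethoxybenzaldehyde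
Product: 11 (S)-4-benzyl-3-[(2S,3S)-3-(3,4-dimethoxyphenyl)-2-[(E)-2-(3,4-dimethoxyphenyl)ethenyl]-3-hydroxypropanoyl]oxazolidin-2-one, via boron dienolate 9 (not isolated), via boron aldolate 10 (not isolated)
Conditions: Bu2BOTf, iPr2NEt, CH2Cl2, −78 → 0 °C; then 8, −78 → 0 °C; pH 7 buffer, MeOH, H2O2, 0 °C
Reagents that add atoms: none
Why: Evans syn aldol, in which the Z dibutylboron dienolate should react at its α-carbon through a closed chair transition state on the face away from the benzyl group of the dipole-opposed auxiliary, setting the acyl α-carbon (future C3, S in the imide) and the carbinol carbon (future C2, S) syn.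

Step 4
Reactants: 11 (S)-4-benzyl-3-[(2S,3S)-3-(3,4-dimethoxyphenyl)-2-[(E)-2-(3,4-dimethoxyphenyl)ethenyl]-3-hydroxypropanoyl]oxazolidin-2-one
Product: 12 (S)-4-benzyl-3-[(2S,3S)-3-(tert-butyldimethylsilyloxy)-3-(3,4-dimethoxyphenyl)-2-[(E)-2-(3,4-dimethoxyphenyl)ethenyl]propanoyl]oxazolidin-2-one
Conditions: TBSOTf, 2,6-lutidine, CH2Cl2, −78 → 0 °C
Reagents that add atoms: tert-butyldimethylsilyl triflate, CC(C)(C)[Si](C)(C)OS(=O)(=O)C(F)(F)F
Why: silylation of a hindered secondary alcohol with a silyl triflate and a non-nucleophilic base, which should neither epimerise the α-centre nor provoke retro-aldol, and which caps the C2 oxygen that would otherwise be a second homoallylic hydroxyl in the key step.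

Step 5
Reactants: 12 (S)-4-benzyl-3-[(2S,3S)-3-(tert-butyldimethylsilyloxy)-3-(3,4-dimethoxyphenyl)-2-[(E)-2-(3,4-dimethoxyphenyl)ethenyl]propanoyl]oxazolidin-2-one
Product: 13 (2R,3S)-3-(tert-butyldimethylsilyloxy)-3-(3,4-dimethoxyphenyl)-2-[(E)-2-(3,4-dimethoxyphenyl)ethenyl]propan-1-ol
Conditions: LiBH4, MeOH (1 equiv), THF, 0 °C
Reagents that add atoms: none
Why: reductive cleavage of the N-acyl oxazolidinone, in which hydride should attack the exocyclic imide carbonyl and give the primary alcohol without touching the silyl ether, the styrene or either stereocentre (the descriptor at C3 changes only because the priorities change).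

Step 6
Reactants: 13 (2R,3S)-3-(tert-butyldimethylsilyloxy)-3-(3,4-dimethoxyphenyl)-2-[(E)-2-(3,4-dimethoxyphenyl)ethenyl]propan-1-ol
Product: 15 (3R,4R)-4-[(S)-(tert-butyldimethylsilyloxy)(3,4-dimethoxyphenyl)methyl]-3-(3,4-dimethoxybenzyl)tetrahydrofuran-2-ol (trans lactol; both anomers), via hydroxy aldehyde 14 (not isolated)
Conditions: Rh(acac)(CO)2 (2 mol %), Ph2POMe (10 mol %), CO/H2 1:1 (40 bar), 4 Å molecular sieves, THF, 40 °C
Reagents that add atoms: carbon monoxide, [C-]#[O+]
Why: Proposed new method: Ph2POMe should exchange its methoxy group for the C9 hydroxyl of 13, so that the phosphorus-bound monovalent rhodium hydride adds across the tethered alkene with Rh at C4 and H at C7' through a six-membered rhodacycle (Rh, P, O, C9, C3, C4); CO insertion, hydrogenolysis of the acyl and exchange at phosphorus then release aldehyde 14 and return the directing group. The closest known reaction type is the branched-selective hydroformylation of homoallylic alcohols to γ-lactols with a catalytic, reversibly bound phosphinite; what is new is the aryl-terminated 1,2-disubstituted alkene, whose intrinsic bias is for the benzylic position. The ring closes by 5-exo-trig addition of the C9 hydroxyl to the C5 formyl group (hemiacetal formation). C4 is controlled by C3 through the chair-like chelate, in which the CH(OSi)Ar group on C3 and the C4–C7' bond of the E-alkene both lie equatorial, which places them trans on the lactol (4R); the anomeric centre at C5 is not controlled and is removed in step 7. The step needs C4-over-C7' regioselectivity, secured by the tether (delivery to C7' would require a seven-membered chelate), helped by the electron-rich arene, which weakens the benzylic preference, and by the silyl cap, which leaves the C9 hydroxyl as the only one able to bind phosphorus.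

Step 7
Reactants: 15 (3R,4R)-4-[(S)-(tert-butyldimethylsilyloxy)(3,4-dimethoxyphenyl)methyl]-3-(3,4-dimethoxybenzyl)tetrahydrofuran-2-ol
Product: 16 (2R,3R)-2-[(S)-(tert-butyldimethylsilyloxy)(3,4-dimethoxyphenyl)methyl]-3-(3,4-dimethoxybenzyl)butane-1,4-diol
Conditions: NaBH4, MeOH, 0 °C → rt
Reagents that add atoms: none
Why: borohydride reduction of a lactol through its open hydroxy-aldehyde tautomer, which should converge both anomers on one diol and leave the silyl ether and the C3 and C4 centres untouched.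

Step 8
Reactants: 16 (2R,3R)-2-[(S)-(tert-butyldimethylsilyloxy)(3,4-dimethoxyphenyl)methyl]-3-(3,4-dimethoxybenzyl)butane-1,4-diol
Product: 18 [(2S,3R,4R)-4-(3,4-dimethoxybenzyl)-2-(3,4-dimethoxyphenyl)tetrahydrofuran-3-yl]methanol, via desilylated triol 17 (not isolated)
Conditions: TsOH·H2O (10 mol %), MeCN/H2O 20:1, 0 °C → rt
Reagents that add atoms: none
Why: acid-catalysed desilylation followed by SN1 cyclodehydration of a 1-aryl-1,4-diol (the classical lignan triol-to-2-aryltetrahydrofuran closure), in which the para-methoxy-stabilised C2 cation should be captured 5-exo by the C5 hydroxyl (the C9 hydroxyl could only give an oxetane) with the aryl group trans to the C3 substituent under substrate control, reinforced by the reversibility of benzylic ether formation, while mild acid and low temperature hold back Friedel–Crafts capture by the other arene.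

Step 9
Reactants: 18 [(2S,3R,4R)-4-(3,4-dimethoxybenzyl)-2-(3,4-dimethoxyphenyl)tetrahydrofuran-3-yl]methanol; 19 angelic acid, (Z)-2-methylbut-2-enoic acid
Product: 20 leoligin, [(2S,3R,4R)-4-(3,4-dimethoxybenzyl)-2-(3,4-dimethoxyphenyl)tetrahydrofuran-3-yl]methyl (Z)-2-methylbut-2-enoate
Conditions: PPh3, DIAD, THF, 0 °C; then 19 and 18, 0 °C → rt
Reagents that add atoms: none
Why: Mitsunobu esterification of a primary alcohol, in which the angelate anion acts only as a nucleophile towards the alkoxyphosphonium ion, so the acid is never activated as an acyl donor and its Z geometry should be kept (C9 is not a stereocentre, so the inversion has no consequence).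

Compound list
1 | (3,4-dimethoxyphenyl)acetaldehyde | COc1ccc(CC=O)cc1OC | starting material
2 | malonic acid | OC(=O)CC(=O)O | starting material
3 | 2-[2-(3,4-dimethoxyphenyl)ethylidene]malonic acid | OC(=O)C(=CCc1ccc(OC)c(OC)c1)C(=O)O | intermediate (not isolated)
4 | (E)-4-(3,4-dimethoxyphenyl)but-3-enoic acid | OC(=O)C/C=C/c1ccc(OC)c(OC)c1 | intermediate
5 | (S)-4-benzyloxazolidin-2-one | O=C1OC[C@H](Cc2ccccc2)N1 | starting material
6 | (E)-4-(3,4-dimethoxyphenyl)but-3-enoic pivalic anhydride | CC(C)(C)C(=O)OC(=O)C/C=C/c1ccc(OC)c(OC)c1 | intermediate (not isolated)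
7 | (S)-4-benzyl-3-[(E)-4-(3,4-dimethoxyphenyl)but-3-enoyl]oxazolidin-2-one | O=C1OC[C@H](Cc2ccccc2)N1C(=O)C/C=C/c1ccc(OC)c(OC)c1 | intermediate
8 | 3,4-dimethoxybenzaldehyde | COc1ccc(C=O)cc1OC | starting material
9 | dibutylboron (Z)-dienolate of imide 7 | CCCCB(CCCC)O/C(N1C(=O)OC[C@@H]1Cc1ccccc1)=C\C=C\c1ccc(OC)c(OC)c1 | intermediate (not isolated)
10 | O-dibutylboryl aldolate of 11 | O=C1OC[C@H](Cc2ccccc2)N1C(=O)[C@@H](/C=C/c1ccc(OC)c(OC)c1)[C@H](OB(CCCC)CCCC)c1ccc(OC)c(OC)c1 | intermediate (not isolated)
11 | (S)-4-benzyl-3-[(2S,3S)-3-(3,4-dimethoxyphenyl)-2-[(E)-2-(3,4-dimethoxyphenyl)ethenyl]-3-hydroxypropanoyl]oxazolidin-2-one | O=C1OC[C@H](Cc2ccccc2)N1C(=O)[C@@H](/C=C/c1ccc(OC)c(OC)c1)[C@H](O)c1ccc(OC)c(OC)c1 | intermediate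
12 | (S)-4-benzyl-3-[(2S,3S)-3-(tert-butyldimethylsilyloxy)-3-(3,4-dimethoxyphenyl)-2-[(E)-2-(3,4-dimethoxyphenyl)ethenyl]propanoyl]oxazolidin-2-one | O=C1OC[C@H](Cc2ccccc2)N1C(=O)[C@@H](/C=C/c1ccc(OC)c(OC)c1)[C@H](O[Si](C)(C)C(C)(C)C)c1ccc(OC)c(OC)c1 | intermediate
13 | (2R,3S)-3-(tert-butyldimethylsilyloxy)-3-(3,4-dimethoxyphenyl)-2-[(E)-2-(3,4-dimethoxyphenyl)ethenyl]propan-1-ol | OC[C@H]([C@H](O[Si](C)(C)C(C)(C)C)c1ccc(OC)c(OC)c1)/C=C/c1ccc(OC)c(OC)c1 | intermediate (key-step precursor)
14 | (2R,3R,4S)-4-(tert-butyldimethylsilyloxy)-2-(3,4-dimethoxybenzyl)-4-(3,4-dimethoxyphenyl)-3-(hydroxymethyl)butanal | O=C[C@H](Cc1ccc(OC)c(OC)c1)[C@H](CO)[C@H](O[Si](C)(C)C(C)(C)C)c1ccc(OC)c(OC)c1 | intermediate (not isolated)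
15 | (3R,4R)-4-[(S)-(tert-butyldimethylsilyloxy)(3,4-dimethoxyphenyl)methyl]-3-(3,4-dimethoxybenzyl)tetrahydrofuran-2-ol (both anomers) | OC1OC[C@H]([C@H](O[Si](C)(C)C(C)(C)C)c2ccc(OC)c(OC)c2)[C@H]1Cc1ccc(OC)c(OC)c1 | intermediate (key-step product)
16 | (2R,3R)-2-[(S)-(tert-butyldimethylsilyloxy)(3,4-dimethoxyphenyl)methyl]-3-(3,4-dimethoxybenzyl)butane-1,4-diol | OC[C@H](Cc1ccc(OC)c(OC)c1)[C@H](CO)[C@H](O[Si](C)(C)C(C)(C)C)c1ccc(OC)c(OC)c1 | intermediate
17 | (2R,3R)-2-(3,4-dimethoxybenzyl)-3-[(S)-(3,4-dimethoxyphenyl)(hydroxy)methyl]butane-1,4-diol | OC[C@H](Cc1ccc(OC)c(OC)c1)[C@H](CO)[C@H](O)c1ccc(OC)c(OC)c1 | intermediate (not isolated)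
18 | [(2S,3R,4R)-4-(3,4-dimethoxybenzyl)-2-(3,4-dimethoxyphenyl)tetrahydrofuran-3-yl]methanol | OC[C@H]1[C@@H](Cc2ccc(OC)c(OC)c2)CO[C@@H]1c1ccc(OC)c(OC)c1 | intermediate
19 | angelic acid, (Z)-2-methylbut-2-enoic acid | C/C=C(/C)C(=O)O | starting material
20 | leoligin, [(2S,3R,4R)-4-(3,4-dimethoxybenzyl)-2-(3,4-dimethoxyphenyl)tetrahydrofuran-3-yl]methyl (Z)-2-methylbut-2-enoate | C/C=C(/C)C(=O)OC[C@H]1[C@@H](Cc2ccc(OC)c(OC)c2)CO[C@@H]1c1ccc(OC)c(OC)c1 | target

Total step count: 9. Longest linear sequence: 9 steps (1 to 20).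

Steps most likely to fail

Step 6 (carries the label). Rhodium may be delivered to the benzylic carbon C7' in competition with the tether, the alkene may be hydrogenated or may migrate, or the two faces of C4 may be poorly distinguished. The fallback uses known chemistry, sets out from 13 and comes back to the route at 16. The C9 hydroxyl is silylated with (bromomethyl)chlorodimethylsilane (Et3N, CH2Cl2, 0 °C) to give the (bromomethyl)dimethylsilyl ether F1. Bu3SnH with AIBN (slow addition, benzene, 80 °C) generates the α-silyl radical, which should add 6-exo-trig to C4 because this leaves the benzylic radical at C7'; hydrogen transfer then gives the 1,2-oxasilinane F2 with its two ring substituents equatorial, that is trans. Tamao oxidation (H2O2, KF, KHCO3, THF/MeOH) cleaves both bonds to silicon and gives diol 16, so that step 7 is no longer needed.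

Step 8. The cation at C2 may close with incomplete trans selectivity, or the electron-rich arene on C7' may capture it in a Friedel–Crafts closure to an aryltetralin if the acid is too strong or the contact too long. The fallback avoids the cation, sets out from 16 and comes back to the route at 20. MsCl and Et3N (CH2Cl2, −20 °C) give the bis-mesylate F3. Bu4NF (THF, 0 °C) frees the C2 alkoxide, which should displace the C5 mesylate 5-exo-tet (attack at C9 would need a four-membered ring) and give the tetrahydrofuranylmethyl mesylate F4; C2 keeps its aldol configuration, which is already that of the target. The remaining mesylate is displaced with cesium (Z)-2-methylbut-2-enoate F5 (made from 19 and Cs2CO3, DMF, 50 °C) to give 20. Steps 8 and 9 are both replaced.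

Step 5. Hydride may attack the ring carbonyl of the auxiliary, because the acyl carbonyl is flanked by an α-branch and a silyloxy group, or the silyl group may migrate to the new primary alkoxide. The fallback changes the order of events, sets out from 11 and comes back to the route at 13. LiBH4/MeOH (THF, 0 °C) on the free aldol, where the hydroxyl assists the cleavage, gives the (1S,2R)-diol F6. TBSOTf (2.5 equiv) and 2,6-lutidine give the bis-silyl ether F7. HF·pyridine (pyridine/THF, 0 °C) removes the primary silyl ether selectively and returns 13.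

Further compounds
F1 | step 6 | (bromomethyl){[(2R,3S)-3-(tert-butyldimethylsilyloxy)-3-(3,4-dimethoxyphenyl)-2-[(E)-2-(3,4-dimethoxyphenyl)ethenyl]propyl]oxy}dimethylsilane | BrC[Si](C)(C)OC[C@H]([C@H](O[Si](C)(C)C(C)(C)C)c1ccc(OC)c(OC)c1)/C=C/c1ccc(OC)c(OC)c1
F2 | step 6 | (4R,5R)-5-[(S)-(tert-butyldimethylsilyloxy)(3,4-dimethoxyphenyl)methyl]-4-(3,4-dimethoxybenzyl)-2,2-dimethyl-1,2-oxasilinane | C[Si]1(C)C[C@H](Cc2ccc(OC)c(OC)c2)[C@@H]([C@H](O[Si](C)(C)C(C)(C)C)c2ccc(OC)c(OC)c2)CO1
F3 | step 8 | (2R,3R)-2-[(S)-(tert-butyldimethylsilyloxy)(3,4-dimethoxyphenyl)methyl]-3-(3,4-dimethoxybenzyl)butane-1,4-diyl dimethanesulfonate | CS(=O)(=O)OC[C@H](Cc1ccc(OC)c(OC)c1)[C@H](COS(C)(=O)=O)[C@H](O[Si](C)(C)C(C)(C)C)c1ccc(OC)c(OC)c1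
F4 | step 8 | [(2S,3R,4R)-4-(3,4-dimethoxybenzyl)-2-(3,4-dimethoxyphenyl)tetrahydrofuran-3-yl]methyl methanesulfonate | CS(=O)(=O)OC[C@H]1[C@@H](Cc2ccc(OC)c(OC)c2)CO[C@@H]1c1ccc(OC)c(OC)c1
F5 | step 8 | cesium (Z)-2-methylbut-2-enoate | C/C=C(/C)C(=O)[O-].[Cs+]
F6 | step 5 | (1S,2R)-1-(3,4-dimethoxyphenyl)-2-[(E)-2-(3,4-dimethoxyphenyl)ethenyl]propane-1,3-diol | OC[C@H]([C@H](O)c1ccc(OC)c(OC)c1)/C=C/c1ccc(OC)c(OC)c1
F7 | step 5 | (2R,3S)-1,3-bis(tert-butyldimethylsilyloxy)-3-(3,4-dimethoxyphenyl)-2-[(E)-2-(3,4-dimethoxyphenyl)ethenyl]propane | CC(C)(C)[Si](C)(C)OC[C@H]([C@H](O[Si](C)(C)C(C)(C)C)c1ccc(OC)c(OC)c1)/C=C/c1ccc(OC)c(OC)c1
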